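**Plan**

- Numbering runs from C1 (the CH2 on furan C3) along the chain to C15 (lactone carbonyl). The enabling feature is the quaternary C12 (CH3, ring oxygen, C13) of the five-membered lactone ring (O, C12, C13, C14, C15): it lies next to the C11 hydroxyl and three atoms from the C15 carbonyl, so it maps onto a C12 ketone between a free C11–OH and a C15 methyl ester.
- Retrosynthetic cuts, in order: C12–CH3 together with the lactone O–C15 bond; C11–C12 (nitroaldol, nitro group as masked ketone); O–CH3 at C6 and C8–CH3; C5–C6 together with the C3–O bond ([2,3]-shift of an allyl propargyl ether); the ether C6–O bond; C3–C4 and C1=C2 back to 3-furaldehyde.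
- Forward: a furyl C1–C5 allylic alcohol (steps 1–4) and a C6–C11 propargylic bromide (steps 5–7) are joined as an ether, rearranged, methylated at C8 and at O6, oxidised at C11 and extended by C12–C15. The γ-lactone, the only ring made, closes in the last step.
- Stereochemistry: C3 comes from a CBS reduction and is relayed to C6 by the [2,3]-Wittig shift, which also sets 3E. 7E comes from trans-hydroalumination, iodination and Negishi methylation. C11 comes from a copper-catalysed asymmetric Henry reaction, and C12 from chelation-controlled 1,2-induction by C11.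

Key step: step 19

Remark: the Henry ligand is taken as the antipode whose copper complex sends the nitronate to the Si face of the C11 aldehyde; both antipodes are available from the two enantiomers of camphor.

**Route**

Step 1
Reactants: 1 3-furaldehyde; 2 diethyl [2-(methoxy(methyl)amino)-2-oxoethyl]phosphonate
Product: 3 (2E)-3-(furan-3-yl)-N-methoxy-N-methylprop-2-enamide
Conditions: NaH, THF, 0 °C → rt
Reagents that add atoms: none
Why: Horner–Wadsworth–Emmons olefination of the aldehyde by the stabilised phosphonate anion should form C1=C2 and deliver C3 directly at the Weinreb amide level needed in step 3.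

Step 2
Reactants: 3 (2E)-3-(furan-3-yl)-N-methoxy-N-methylprop-2-enamide
Product: 4 3-(furan-3-yl)-N-methoxy-N-methylpropanamide
Conditions: H2 (1 atm), 5% Pd/C, EtOAc, rt, stopped after one equivalent of H2
Reagents that add atoms: none
Why: Catalytic hydrogenation should saturate the conjugated C1=C2 bond much faster than the aromatic furan ring or the N–O bond.

Step 3
Reactants: 4 3-(furan-3-yl)-N-methoxy-N-methylpropanamide; 5 isopropenylmagnesium bromide
Product: 7 1-(furan-3-yl)-4-methylpent-4-en-3-one, via magnesium hemiaminal chelate 6 (not isolated)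
Conditions: THF, 0 °C; poured into cold 1 M HCl
Reagents that add atoms: none
Why: Weinreb ketone synthesis, in which the chelated tetrahedral adduct survives until the cold acidic quench, so that only one isopropenyl group adds (C3–C4 bond) and the liberated amine is protonated before it can add to the enone.

Step 4
Reactants: 7 1-(furan-3-yl)-4-methylpent-4-en-3-one
Product: 8 (3R)-5-(furan-3-yl)-2-methylpent-1-en-3-ol
Conditions: (S)-1-methyl-3,3-diphenyltetrahydro-1H,3H-pyrrolo[1,2-c][1,3,2]oxazaborole [(S)-Me-CBS] (20 mol %), catecholborane, toluene, −78 °C; MeOH, then aq. NaOH wash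
Reagents that add atoms: none
Why: Corey–Bakshi–Shibata reduction, in which the oxazaborolidine binds the carbonyl anti to the larger isopropenyl group and delivers hydride to one face, which should give the (3R) alcohol, while catecholborane at −78 °C leaves the 1,1-disubstituted alkene alone.

Step 5
Reactants: 9 pent-4-yn-1-ol
Product: 10 tert-butyldimethyl(pent-4-yn-1-yloxy)silane
Conditions: TBSCl, imidazole, CH2Cl2, 0 °C → rt
Reagents that add atoms: tert-butyldimethylsilyl chloride, CC(C)(C)[Si](C)(C)Cl
Why: Standard silylation of a primary alcohol gives an ether that tolerates the organolithium, aluminate and alkoxide steps that follow.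

Step 6
Reactants: 10 tert-butyldimethyl(pent-4-yn-1-yloxy)silane
Product: 12 6-[(tert-butyldimethylsilyl)oxy]hex-2-yn-1-ol, via lithium acetylide 11 (not isolated)
Conditions: n-BuLi, THF, −78 °C; (CH2O)n, −78 °C → rt; H2O
Reagents that add atoms: formaldehyde (from paraformaldehyde), C=O
Why: Addition of the lithium acetylide to formaldehyde supplies C6 as a propargylic CH2OH.

Step 7
Reactants: 12 6-[(tert-butyldimethylsilyl)oxy]hex-2-yn-1-ol
Product: 13 [(6-bromohex-4-yn-1-yl)oxy](tert-butyl)dimethylsilane
Conditions: CBr4, PPh3, CH2Cl2, 0 °C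
Reagents that add atoms: carbon tetrabromide, BrC(Br)(Br)Br
Why: The Appel reaction converts the primary propargylic alcohol into the bromide under neutral conditions that leave the silyl ether intact.

Step 8
Reactants: 8 (3R)-5-(furan-3-yl)-2-methylpent-1-en-3-ol; 13 [(6-bromohex-4-yn-1-yl)oxy](tert-butyl)dimethylsilane
Product: 14 tert-butyl{[6-{[(3R)-5-(furan-3-yl)-2-methylpent-1-en-3-yl]oxy}hex-4-yn-1-yl]oxy}dimethylsilane
Conditions: NaH, THF, 0 °C; then 13, n-Bu4NI (cat.), THF/DMF, 0 °C → rt
Reagents that add atoms: none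
Why: Williamson ether synthesis by SN2 attack of the sodium alkoxide on the primary propargylic bromide forms the C3–O–C6 ether without touching the C3 stereocentre.

Step 9
Reactants: 14 tert-butyl{[6-{[(3R)-5-(furan-3-yl)-2-methylpent-1-en-3-yl]oxy}hex-4-yn-1-yl]oxy}dimethylsilane
Product: 16 (6S,8E)-1-[(tert-butyldimethylsilyl)oxy]-11-(furan-3-yl)-8-methylundec-8-en-4-yn-6-ol, via lithiated propargyl ether 15 (not isolated)
Conditions: n-BuLi (1.5 equiv), THF, −78 °C; H2O at −78 °C
Reagents that add atoms: none
Why: [2,3]-Wittig rearrangement, in which the propargyl-stabilised α-oxy carbanion attacks the alkene terminus C5 through a five-membered envelope with the C3 substituent pseudo-equatorial (giving 3E) and the alkynyl group exo, so that the (3R) configuration should be relayed suprafacially to (6S) as C3–O breaks and C5–C6 forms.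

Step 10
Reactants: 16 (6S,8E)-1-[(tert-butyldimethylsilyl)oxy]-11-(furan-3-yl)-8-methylundec-8-en-4-yn-6-ol
Product: 18 (4Z,6S,8E)-1-[(tert-butyldimethylsilyl)oxy]-11-(furan-3-yl)-4-iodo-8-methylundeca-4,8-dien-6-ol, via cyclic alkenylalanate 17 (not isolated)
Conditions: NaAlH2(OCH2CH2OMe)2, THF, 0 °C → rt; I2, THF, −78 °C; aq. Na2S2O3
Reagents that add atoms: iodine, II
Why: Hydroxyl-directed trans-hydroalumination of the propargylic alcohol places aluminium on C8 in a five-membered alkoxyalanate, and iodinolysis with retention should give the (7Z)-8-iodo allylic alcohol.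

Step 11
Reactants: 18 (4Z,6S,8E)-1-[(tert-butyldimethylsilyl)oxy]-11-(furan-3-yl)-4-iodo-8-methylundeca-4,8-dien-6-ol
Product: 19 (4E,6S,8E)-1-[(tert-butyldimethylsilyl)oxy]-11-(furan-3-yl)-4,8-dimethylundeca-4,8-dien-6-ol
Conditions: MeZnCl (3 equiv), Pd(PPh3)4 (5 mol %), THF, 0 °C → rt
Reagents that add atoms: methylzinc chloride, C[Zn]Cl
Why: Negishi coupling of the alkenyl iodide proceeds with retention of geometry, so the methyl group takes the place of iodine cis to C6 and the C7=C8 bond becomes 7E.

Step 12
Reactants: 19 (4E,6S,8E)-1-[(tert-butyldimethylsilyl)oxy]-11-(furan-3-yl)-4,8-dimethylundeca-4,8-dien-6-ol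
Product: 20 tert-butyl{[(4E,6S,8E)-11-(furan-3-yl)-6-methoxy-4,8-dimethylundeca-4,8-dien-1-yl]oxy}dimethylsilane
Conditions: NaH, MeI, THF/DMF, 0 °C → rt
Reagents that add atoms: iodomethane, CI
Why: Williamson methylation of the sodium alkoxide installs the C6 methyl ether without any bond change at the stereocentre.

Step 13
Reactants: 20 tert-butyl{[(4E,6S,8E)-11-(furan-3-yl)-6-methoxy-4,8-dimethylundeca-4,8-dien-1-yl]oxy}dimethylsilane
Product: 21 (4E,6S,8E)-11-(furan-3-yl)-6-methoxy-4,8-dimethylundeca-4,8-dien-1-ol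
Conditions: n-Bu4NF, THF, 0 °C → rt
Reagents that add atoms: none
Why: Fluoride cleaves the primary silyl ether while the furan, both alkenes and the allylic methyl ether are inert.

Step 14
Reactants: 21 (4E,6S,8E)-11-(furan-3-yl)-6-methoxy-4,8-dimethylundeca-4,8-dien-1-ol
Product: 22 (4E,6S,8E)-11-(furan-3-yl)-6-methoxy-4,8-dimethylundeca-4,8-dienal
Conditions: Dess–Martin periodinane, pyridine, CH2Cl2, 0 °C → rt
Reagents that add atoms: none
Why: Dess–Martin oxidation should stop at the C11 aldehyde under buffered conditions that spare the furan and the allylic ether.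

Step 15
Reactants: 22 (4E,6S,8E)-11-(furan-3-yl)-6-methoxy-4,8-dimethylundeca-4,8-dienal; 23 methyl 4-nitrobutanoate
Product: 24 methyl (4RS,5R,8E,10S,12E)-15-(furan-3-yl)-5-hydroxy-10-methoxy-8,12-dimethyl-4-nitropentadeca-8,12-dienoate
Conditions: Cu(OAc)2·H2O (10 mol %), N-(pyridin-2-ylmethyl)isobornylamine ligand (11 mol %), i-Pr2NEt, EtOH, −20 °C, 23 in excess
Reagents that add atoms: none
Why: Catalytic asymmetric Henry (nitroaldol) reaction, in which the chiral aminopyridine complex of divalent copper binds aldehyde and nitronate and directs C12 to the Si face of the C11 carbonyl, which should set (11R), while both C12 epimers are usable because C12 becomes a carbonyl carbon in step 17.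

Step 16
Reactants: 24 methyl (4RS,5R,8E,10S,12E)-15-(furan-3-yl)-5-hydroxy-10-methoxy-8,12-dimethyl-4-nitropentadeca-8,12-dienoate
Product: 25 methyl (4RS,5R,8E,10S,12E)-15-(furan-3-yl)-10-methoxy-8,12-dimethyl-4-nitro-5-[(triethylsilyl)oxy]pentadeca-8,12-dienoate
Conditions: TESCl, imidazole, DMF, 0 °C
Reagents that add atoms: chlorotriethylsilane, CC[Si](Cl)(CC)CC
Why: Silylation blocks the C11 hydroxyl so that nitronate formation in the next step cannot start a retro-nitroaldol cleavage or scramble C11.

Step 17
Reactants: 25 methyl (4RS,5R,8E,10S,12E)-15-(furan-3-yl)-10-methoxy-8,12-dimethyl-4-nitro-5-[(triethylsilyl)oxy]pentadeca-8,12-dienoate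
Product: 27 methyl (5R,8E,10S,12E)-15-(furan-3-yl)-10-methoxy-8,12-dimethyl-4-oxo-5-[(triethylsilyl)oxy]pentadeca-8,12-dienoate, via sodium nitronate 26 (not isolated)
Conditions: NaOMe (1.1 equiv), MeOH, 0 °C; added to aq. TiCl3 (5 equiv), NH4OAc (pH 5–6), THF/H2O, 0 °C → rt
Reagents that add atoms: water, O
Why: Nef reaction in its reductive variant, in which the nitronate is reduced by trivalent titanium at pH 5–6 to the imine, which hydrolyses to the C12 ketone without acid strong enough to harm the furan or the allylic ether.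

Step 18
Reactants: 27 methyl (5R,8E,10S,12E)-15-(furan-3-yl)-10-methoxy-8,12-dimethyl-4-oxo-5-[(triethylsilyl)oxy]pentadeca-8,12-dienoate
Product: 28 methyl (5R,8E,10S,12E)-15-(furan-3-yl)-5-hydroxy-10-methoxy-8,12-dimethyl-4-oxopentadeca-8,12-dienoate
Conditions: HF·pyridine, pyridine, THF, 0 °C; used at once
Reagents that add atoms: none
Why: Buffered HF·pyridine removes the secondary triethylsilyl ether without base, so the α-hydroxy ketone should be released without enolisation at C11.

Step 19
Reactants: 28 methyl (5R,8E,10S,12E)-15-(furan-3-yl)-5-hydroxy-10-methoxy-8,12-dimethyl-4-oxopentadeca-8,12-dienoate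
Product: 31 (5S)-5-[(1R,4E,6S,8E)-11-(furan-3-yl)-1-hydroxy-6-methoxy-4,8-dimethylundeca-4,8-dien-1-yl]-5-methyloxolan-2-one (CNP0306177.2), via bromomagnesium alkoxide chelate 29 (not isolated), via bis(bromomagnesium) diolate ester 30 (not isolated)
Conditions: MeMgBr (2.3 equiv), THF, −78 → 0 °C; H2O quench; then PPTS (cat.), CH2Cl2, rt
Reagents that add atoms: methylmagnesium bromide, C[Mg]Br
Why: The first equivalent of MeMgBr deprotonates the C11 hydroxyl and the magnesium alkoxide binds the C12 carbonyl oxygen in a rigid five-membered chelate (Mg, O, C11, C12, O), after which the second equivalent adds methyl to C12 from the chelate face that carries the small C11–H, opposite the C10 chain. The closest known reaction type is the chelation-controlled (Cram cyclic model) Grignard addition to α-hydroxy and α-alkoxy ketones, followed by lactonisation of a γ-hydroxy ester. The γ-lactone ring (O, C12, C13, C14, C15) closes by 5-exo-trig attack of the C12 alkoxide on the C15 ester carbonyl with loss of methoxide, on warming or during the mildly acidic work-up. The new C12 stereocentre is controlled by the C11 stereocentre through the chelate (1,2-induction), which for (11R) should give (12S). The step needs one ketone face, ketone before ester and an intact C11 centre: the chelate supplies the first, the low temperature and small excess of Grignard reagent the second, and the C11 alkoxide, which disfavours enolisation towards C11, the third. Any six-membered lactone formed through the C11 oxygen should equilibrate to the more stable five-membered lactone under the pyridinium p-toluenesulfonate treatment.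

**Compound list**

1 | 3-furaldehyde | O=Cc1ccoc1 | starting material
2 | diethyl [2-(methoxy(methyl)amino)-2-oxoethyl]phosphonate | CCOP(=O)(CC(=O)N(C)OC)OCC | starting material
3 | (2E)-3-(furan-3-yl)-N-methoxy-N-methylprop-2-enamide | CON(C)C(=O)/C=C/c1ccoc1 | intermediate
4 | 3-(furan-3-yl)-N-methoxy-N-methylpropanamide | CON(C)C(=O)CCc1ccoc1 | intermediate
5 | isopropenylmagnesium bromide (commercial THF solution) | C=C(C)[Mg]Br | starting material
6 | bromomagnesium hemiaminal chelate of the Weinreb adduct | C=C(C)C(CCc1ccoc1)(O[Mg]Br)N(C)OC | intermediate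
7 | 1-(furan-3-yl)-4-methylpent-4-en-3-one | C=C(C)C(=O)CCc1ccoc1 | intermediate
8 | (3R)-5-(furan-3-yl)-2-methylpent-1-en-3-ol | C=C(C)[C@H](O)CCc1ccoc1 | intermediate
9 | pent-4-yn-1-ol | C#CCCCO | starting material
10 | tert-butyldimethyl(pent-4-yn-1-yloxy)silane | C#CCCCO[Si](C)(C)C(C)(C)C | intermediate
11 | lithium acetylide of 10 | [Li]C#CCCCO[Si](C)(C)C(C)(C)C | intermediate
12 | 6-[(tert-butyldimethylsilyl)oxy]hex-2-yn-1-ol | OCC#CCCCO[Si](C)(C)C(C)(C)C | intermediate
13 | [(6-bromohex-4-yn-1-yl)oxy](tert-butyl)dimethylsilane | BrCC#CCCCO[Si](C)(C)C(C)(C)C | intermediate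
14 | tert-butyl{[6-{[(3R)-5-(furan-3-yl)-2-methylpent-1-en-3-yl]oxy}hex-4-yn-1-yl]oxy}dimethylsilane | C=C(C)[C@H](OCC#CCCCO[Si](C)(C)C(C)(C)C)CCc1ccoc1 | intermediate
15 | ether 14 lithiated at the propargylic O–CH position (C6) | C=C(C)[C@H](OC([Li])C#CCCCO[Si](C)(C)C(C)(C)C)CCc1ccoc1 | intermediate
16 | (6S,8E)-1-[(tert-butyldimethylsilyl)oxy]-11-(furan-3-yl)-8-methylundec-8-en-4-yn-6-ol | CC(C)(C)[Si](C)(C)OCCCC#C[C@@H](O)C/C(C)=C/CCc1ccoc1 | intermediate
17 | sodium cyclic alkenylalanate (five-membered ring Al, O, C6, C7, C8; two 2-methoxyethoxy groups on Al) | [Na+].COCCO[Al-]1(OCCOC)O[C@@H](C/C(C)=C/CCc2ccoc2)C=C1CCCO[Si](C)(C)C(C)(C)C | intermediate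
18 | (4Z,6S,8E)-1-[(tert-butyldimethylsilyl)oxy]-11-(furan-3-yl)-4-iodo-8-methylundeca-4,8-dien-6-ol | CC(C)(C)[Si](C)(C)OCCC/C(I)=C/[C@@H](O)C/C(C)=C/CCc1ccoc1 | intermediate
19 | (4E,6S,8E)-1-[(tert-butyldimethylsilyl)oxy]-11-(furan-3-yl)-4,8-dimethylundeca-4,8-dien-6-ol | CC(C)(C)[Si](C)(C)OCCC/C(C)=C/[C@@H](O)C/C(C)=C/CCc1ccoc1 | intermediate
20 | tert-butyl{[(4E,6S,8E)-11-(furan-3-yl)-6-methoxy-4,8-dimethylundeca-4,8-dien-1-yl]oxy}dimethylsilane | CO[C@H](/C=C(\C)CCCO[Si](C)(C)C(C)(C)C)C/C(C)=C/CCc1ccoc1 | intermediate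
21 | (4E,6S,8E)-11-(furan-3-yl)-6-methoxy-4,8-dimethylundeca-4,8-dien-1-ol | CO[C@H](/C=C(\C)CCCO)C/C(C)=C/CCc1ccoc1 | intermediate
22 | (4E,6S,8E)-11-(furan-3-yl)-6-methoxy-4,8-dimethylundeca-4,8-dienal | CO[C@H](/C=C(\C)CCC=O)C/C(C)=C/CCc1ccoc1 | intermediate
23 | methyl 4-nitrobutanoate | COC(=O)CCC[N+](=O)[O-] | starting material
24 | methyl (4RS,5R,8E,10S,12E)-15-(furan-3-yl)-5-hydroxy-10-methoxy-8,12-dimethyl-4-nitropentadeca-8,12-dienoate | CO[C@H](/C=C(\C)CC[C@@H](O)C(CCC(=O)OC)[N+](=O)[O-])C/C(C)=C/CCc1ccoc1 | intermediate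
25 | methyl (4RS,5R,8E,10S,12E)-15-(furan-3-yl)-10-methoxy-8,12-dimethyl-4-nitro-5-[(triethylsilyl)oxy]pentadeca-8,12-dienoate | CO[C@H](/C=C(\C)CC[C@@H](O[Si](CC)(CC)CC)C(CCC(=O)OC)[N+](=O)[O-])C/C(C)=C/CCc1ccoc1 | intermediate
26 | sodium nitronate of 25 | [Na+].CO[C@H](/C=C(\C)CC[C@@H](O[Si](CC)(CC)CC)C(CCC(=O)OC)=[N+]([O-])[O-])C/C(C)=C/CCc1ccoc1 | intermediate
27 | methyl (5R,8E,10S,12E)-15-(furan-3-yl)-10-methoxy-8,12-dimethyl-4-oxo-5-[(triethylsilyl)oxy]pentadeca-8,12-dienoate | CO[C@H](/C=C(\C)CC[C@@H](O[Si](CC)(CC)CC)C(=O)CCC(=O)OC)C/C(C)=C/CCc1ccoc1 | intermediate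
28 | methyl (5R,8E,10S,12E)-15-(furan-3-yl)-5-hydroxy-10-methoxy-8,12-dimethyl-4-oxopentadeca-8,12-dienoate | CO[C@H](/C=C(\C)CC[C@@H](O)C(=O)CCC(=O)OC)C/C(C)=C/CCc1ccoc1 | intermediate
29 | C11 bromomagnesium alkoxide of 28, chelated to the C12 carbonyl | CO[C@H](/C=C(\C)CC[C@@H](O[Mg]Br)C(=O)CCC(=O)OC)C/C(C)=C/CCc1ccoc1 | intermediate
30 | bis(bromomagnesium) alkoxide of the (11R,12S)-11,12-dihydroxy-12-methyl methyl ester | CO[C@H](/C=C(\C)CC[C@@H](O[Mg]Br)[C@@](C)(O[Mg]Br)CCC(=O)OC)C/C(C)=C/CCc1ccoc1 | intermediate
31 | (5S)-5-[(1R,4E,6S,8E)-11-(furan-3-yl)-1-hydroxy-6-methoxy-4,8-dimethylundeca-4,8-dien-1-yl]-5-methyloxolan-2-one (CNP0306177.2) | CO[C@H](/C=C(\C)CC[C@@H](O)[C@]1(C)CCC(=O)O1)C/C(C)=C/CCc1ccoc1 | target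

**Step count and risks**

Total step count: 19. Longest linear sequence: 16 steps (steps 1–4 and 8–19, from 3-furaldehyde); steps 5–7 form a three-step side branch from pent-4-yn-1-ol.

Steps most likely to fail:

1. Step 9. The chirality relay may leak if the alkynyl group partly takes the endo position in the envelope, or if the C3 substituent partly sits pseudo-axial, so that C6 is formed with insufficient enantiomeric purity. The fallback sets out from compound 16 as obtained: oxidation with MnO2 in CH2Cl2 should give the ynone F1, and Noyori asymmetric transfer hydrogenation with RuCl[(S,S)-TsDPEN](p-cymene) in i-PrOH, which reduces alkyl alkynyl ketones under catalyst control, should return (6S)-configured 16. The C6 configuration is then fixed by the catalyst instead of by the relay, and the route is rejoined at compound 16.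

2. Step 17. Under methoxide the nitronate may expel triethylsilanolate by β-elimination, or the reduction may stall at the oxime stage. The fallback sets out from compound 25 and avoids alkoxide base: reduction of the nitro group with SnCl2, PhSH and Et3N in MeCN should give the isolable oxime F2, which is then cleaved reductively with aqueous TiCl3 buffered by NH4OAc. The route is rejoined at compound 27.

3. Step 19. Facial selectivity may be poor if the magnesium alkoxide chelate is loosened by solvent or aggregation, and the Grignard reagent may attack the ester while the mixture warms. The fallback sets out from compound 28 and keeps the same C12–CH3 bond formation and lactone closure, but replaces the alkoxide chelate by an ether chelate. MOMCl and i-Pr2NEt should give the methoxymethyl ether F3, and MeMgBr (1.2 equiv) in CH2Cl2/Et2O at −78 °C should add through the chelate between the ether oxygen and the carbonyl. Only the C12 alkoxide is then free to lactonise, which should give the protected lactone F4. ZnBr2 and n-PrSH in CH2Cl2 at 0 °C remove the acetal, and the route is rejoined at compound 31.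

Further compounds
F1 | step 9 | (8E)-1-[(tert-butyldimethylsilyl)oxy]-11-(furan-3-yl)-8-methylundec-8-en-4-yn-6-one | CC(C)(C)[Si](C)(C)OCCCC#CC(=O)C/C(C)=C/CCc1ccoc1
F2 | step 17 | methyl (5R,8E,10S,12E)-15-(furan-3-yl)-4-(hydroxyimino)-10-methoxy-8,12-dimethyl-5-[(triethylsilyl)oxy]pentadeca-8,12-dienoate | CO[C@H](/C=C(\C)CC[C@@H](O[Si](CC)(CC)CC)C(CCC(=O)OC)=NO)C/C(C)=C/CCc1ccoc1
F3 | step 19 | methyl (5R,8E,10S,12E)-15-(furan-3-yl)-10-methoxy-5-(methoxymethoxy)-8,12-dimethyl-4-oxopentadeca-8,12-dienoate | CO[C@H](/C=C(\C)CC[C@@H](OCOC)C(=O)CCC(=O)OC)C/C(C)=C/CCc1ccoc1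
F4 | step 19 | (5S)-5-[(1R,4E,6S,8E)-11-(furan-3-yl)-6-methoxy-1-(methoxymethoxy)-4,8-dimethylundeca-4,8-dien-1-yl]-5-methyloxolan-2-one | CO[C@H](/C=C(\C)CC[C@@H](OCOC)[C@]1(C)CCC(=O)O1)C/C(C)=C/CCc1ccoc1
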